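## Retrosynthetic overview

1. Target ⇐ its hepta-O-methyl ether, by one global demethylation at the end.
2. Hepta-O-methyl ether ⇐ the corresponding alkene (double bond in the seven-membered ring, at the carbon carrying the pendant aryl). Hydrogenation from the convex face sets that stereocentre relative to the ring-fusion methine.
3. Alkene ⇐ an open biaryl with an E-stilbene arm on the resorcinol ring and a diarylalkyne arm on the central ring. One chiral Brønsted acid operation closes the six-membered ring (stilbene protonation/Friedel–Crafts, sets the ring-fusion methine), then the seven-membered ring (alkyne protonation/7-endo Friedel–Crafts).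
4. Biaryl ⇐ bromostilbene + bromoaryl boronate + aryl acetylene (one-pot Sonogashira/Suzuki); bromostilbene ⇐ 2-bromo-3,5-dimethoxybenzaldehyde + benzylic phosphonate (Horner–Wadsworth–Emmons).
5. Ring order: biaryl bond between the preformed rings A and C, then the six-membered ring, then the seven-membered ring (the last two in the same flask).

Labels: ring A = resorcinol ring; ring B = catechol ring fused to the seven-membered ring; ring C = central phenol ring; ring D = pendant catechol ring. C-w = CH2 between ring A and C-x; C-x = CH shared by the six- and seven-membered rings; C-y = CH bearing ring D; C-z = CH2 between C-y and ring C. The target is (xR,yS), with the hydrogens on C-x and C-y cis across the seven-membered ring.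

Assumption: diethyl (3,4-dimethoxybenzyl)phosphonate and the pinacol boronate of 3-bromo-5-methoxybenzene are bought as catalogue reagents.

Assumption: step 3 is written for the enantiomer of the chiral acid that delivers (xR)-9; the sense of induction cannot be predicted, so that enantiomer is fixed in a first screen.

## Route

Step 1
Reactants: 1 2-bromo-3,5-dimethoxybenzaldehyde; 2 diethyl (3,4-dimethoxybenzyl)phosphonate
Product: 3 (E)-2-bromo-1-[2-(3,4-dimethoxyphenyl)ethenyl]-3,5-dimethoxybenzene
Conditions: KOtBu, THF, 0 °C → rt
Reagents that add atoms: none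
Why: Horner–Wadsworth–Emmons olefination of an aromatic aldehyde with a benzylic phosphonate anion gives the E-stilbene with high selectivity and leaves the aryl bromide untouched.

Step 2
Reactants: 4 2-(3-bromo-5-methoxyphenyl)-4,4,5,5-tetramethyl-1,3,2-dioxaborolane; 5 4-ethynyl-1,2-dimethoxybenzene; 3 (E)-2-bromo-1-[2-(3,4-dimethoxyphenyl)ethenyl]-3,5-dimethoxybenzene
Product: 7 (E)-2-[2-(3,4-dimethoxyphenyl)ethenyl]-5'-[(3,4-dimethoxyphenyl)ethynyl]-3',4,6-trimethoxy-1,1'-biphenyl, via alkynyl boronate 6 (not isolated)
Conditions: 4, 5, Pd(PPh3)2Cl2 (2 mol%), CuI (4 mol%), iPr2NH, THF, 60 °C; then 3, Pd(OAc)2, SPhos (2-dicyclohexylphosphino-2',6'-dimethoxybiphenyl), K3PO4, H2O, 80 °C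
Reagents that add atoms: none
Why: Sonogashira coupling of the aryl bromide of 4 under anhydrous amine/CuI conditions leaves the pinacol boronate intact; adding the hindered bromide 3, aqueous K3PO4 and the SPhos-ligated palladium catalyst then triggers Suzuki–Miyaura biaryl coupling in the same flask, with no stereocentre formed and the E-alkene and the alkyne unaffected.

Step 3
Reactants: 7 (E)-2-[2-(3,4-dimethoxyphenyl)ethenyl]-5'-[(3,4-dimethoxyphenyl)ethynyl]-3',4,6-trimethoxy-1,1'-biphenyl
Product: 9 (xR)-hepta-O-methyl-y,z-didehydro target (pentacyclic alkene; C-y=C-z in the seven-membered ring), via dihydrophenanthrene alkyne 8 (not isolated)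
Conditions: IDPi (imidodiphosphorimidate acid from two homochiral 3,3'-bis[3,5-bis(trifluoromethyl)phenyl]-BINOL units, both P=N–SO2CF3; 10 mol%, its enantiomer chosen for xR), CHCl3 (0.02 M), 5 Å MS, 0 °C, then 50 °C
Reagents that add atoms: none
Why: Proposed new method: the confined chiral acid protonates the stilbene at C-w to give the 3,4-dimethoxybenzylic cation at C-x as a contact ion pair with one face closed by the chiral anion, and ring C attacks it para to its methoxy group to close the six-membered ring and set C-x as R (enantiodetermining); on warming the same acid protonates the alkyne at C-z to the aryl-stabilised vinyl cation at C-y, which ring B traps para to its methoxy group in a 7-endo Friedel–Crafts closure that creates no stereocentre; the closest known reaction types are IDPi-catalysed asymmetric intramolecular hydroarylation of olefins and Brønsted-acid-catalysed intramolecular hydroarylation of electron-rich diarylalkynes.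

Step 4
Reactants: 9 (xR)-hepta-O-methyl-y,z-didehydro target
Product: 10 (xR,yS)-hepta-O-methyl target
Conditions: H2 (3 atm), 10% Pd/C, EtOAc–EtOH, rt
Reagents that add atoms: none
Why: Heterogeneous syn-hydrogenation of the triaryl-substituted alkene; the ring fusion forces C-w into the plane of ring C, so the boat-shaped seven-membered ring is locked with H on C-x pseudo-axial on the convex face while rings B and C block the concave face, and both hydrogens therefore add from the convex face, cis to H on C-x, which sets C-y as S.

Step 5
Reactants: 10 (xR,yS)-hepta-O-methyl target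
Product: 11 CNP0306974.1, the (xR,yS)-heptaphenol
Conditions: BBr3 (12 equiv), CH2Cl2, −78 °C → rt; then MeOH, H2O, 0 °C, under argon
Reagents that add atoms: none
Why: Lewis-acid cleavage of aryl methyl ethers by BBr3 (bromide attack on the O-methyl of the boron-bound ether) removes all seven methyl groups, and the two benzylic C–H stereocentres carry no leaving group and are not touched.

## Compound list

1 | 2-bromo-3,5-dimethoxybenzaldehyde | O=Cc1cc(OC)cc(OC)c1Br | starting material
2 | diethyl (3,4-dimethoxybenzyl)phosphonate | CCOP(=O)(OCC)Cc1ccc(OC)c(OC)c1 | starting material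
3 | (E)-2-bromo-1-[2-(3,4-dimethoxyphenyl)ethenyl]-3,5-dimethoxybenzene | COc1cc(OC)c(Br)c(/C=C/c2ccc(OC)c(OC)c2)c1 | intermediate
4 | 2-(3-bromo-5-methoxyphenyl)-4,4,5,5-tetramethyl-1,3,2-dioxaborolane | COc1cc(Br)cc(c1)B1OC(C)(C)C(C)(C)O1 | starting material
5 | 4-ethynyl-1,2-dimethoxybenzene | C#Cc1ccc(OC)c(OC)c1 | starting material
6 | 2-{3-[(3,4-dimethoxyphenyl)ethynyl]-5-methoxyphenyl}-4,4,5,5-tetramethyl-1,3,2-dioxaborolane | COc1cc(cc(c1)B1OC(C)(C)C(C)(C)O1)C#Cc1ccc(OC)c(OC)c1 | intermediate (not isolated)
7 | (E)-2-[2-(3,4-dimethoxyphenyl)ethenyl]-5'-[(3,4-dimethoxyphenyl)ethynyl]-3',4,6-trimethoxy-1,1'-biphenyl | COc1cc(OC)c(c(/C=C/c2ccc(OC)c(OC)c2)c1)-c1cc(OC)cc(c1)C#Cc1ccc(OC)c(OC)c1 | intermediate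
8 | (10R)-10-(3,4-dimethoxyphenyl)-1-[(3,4-dimethoxyphenyl)ethynyl]-3,5,7-trimethoxy-9,10-dihydrophenanthrene | COc1cc(OC)c2c(c1)C[C@H](c1ccc(OC)c(OC)c1)c1c(C#Cc3ccc(OC)c(OC)c3)cc(OC)cc1-2 | intermediate (not isolated)
9 | (xR)-hepta-O-methyl-y,z-didehydro target: 9,10-dihydrophenanthrene of rings A and C whose C-x and ring C peri carbon are bridged by ring B and a C-y(ring D)=C-z alkene | COc1cc(OC)c2c(c1)C[C@@H]1c3cc(OC)c(OC)cc3C(c3ccc(OC)c(OC)c3)=Cc3cc(OC)cc-2c31 | intermediate
10 | (xR,yS)-hepta-O-methyl target | COc1cc(OC)c2c(c1)C[C@@H]1c3cc(OC)c(OC)cc3[C@H](c3ccc(OC)c(OC)c3)Cc3cc(OC)cc-2c31 | intermediate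
11 | CNP0306974.1, (xR,yS)-heptaphenol: 9,10-dihydrophenanthrene of rings A and C fused through C-x to a dibenzocycloheptane of rings B and C, ring D on C-y | Oc1cc(O)c2c(c1)C[C@@H]1c3cc(O)c(O)cc3[C@H](c3ccc(O)c(O)c3)Cc3cc(O)cc-2c31 | target

## Step count and risks

Total step count: 5. Longest linear sequence: 5 (1 → 3 → 7 → 9 → 10 → 11).

Steps most likely to fail:

**Step 3.** The sense and level of enantio-induction in the ion-pair Friedel–Crafts closure are untested. Ring C could also be attacked ortho instead of para to its methoxy group. The vinyl cation could abstract hydride from C-x, which would lead to an achiral phenanthrene. Fallback: from 7, the same two ring closures are run without asymmetric induction, HN(SO2CF3)2 (10 mol%) in CH2Cl2 at 0 °C, to give racemic pentacyclic alkene F1. Preparative supercritical-fluid chromatography on an amylose tris(3,5-dimethylphenylcarbamate) phase separates it into 9 and the unwanted (xS)-alkene F2, and the route is rejoined at 9.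

**Step 4.** The hindered triaryl alkene may reduce slowly on the metal surface, or the facial selectivity may be eroded. Fallback: from 9, ionic hydrogenation with Et3SiH and CF3CO2H in CH2Cl2 at −20 °C. Protonation at C-z gives the doubly benzylic cation at C-y, and the silane delivers hydride to the same open convex face, giving 10 directly. This makes no compound outside the list (F0).

**Step 2.** Bromide 3 is electron-rich and flanked by two ortho substituents, so oxidative addition in the Suzuki stage may be slow and boronate 6 may protodeboronate. Fallback: from 1, with alkynyl boronate 6 generated from 4 and 5 as before, the Suzuki stage is run on the more reactive ortho-formyl bromide 1 (Pd(OAc)2, SPhos, K3PO4, THF–H2O, 60 °C) to give biaryl aldehyde F3. The stilbene is then installed last by Horner–Wadsworth–Emmons olefination with 2 (KOtBu, THF), which returns to the route at 7.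

## Further compounds

F1 | step 3 | racemic 9 (1:1 mixture of 9 and F2) | COc1cc(OC)c2c(c1)CC1c3cc(OC)c(OC)cc3C(c3ccc(OC)c(OC)c3)=Cc3cc(OC)cc-2c31
F2 | step 3 | (xS)-enantiomer of 9 | COc1cc(OC)c2c(c1)C[C@H]1c3cc(OC)c(OC)cc3C(c3ccc(OC)c(OC)c3)=Cc3cc(OC)cc-2c31
F0 | step 4 | none | none
F3 | step 2 | 5'-[(3,4-dimethoxyphenyl)ethynyl]-3',4,6-trimethoxy-[1,1'-biphenyl]-2-carbaldehyde | COc1cc(OC)c(c(C=O)c1)-c1cc(OC)cc(c1)C#Cc1ccc(OC)c(OC)c1
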